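**Retrosynthetic overview**

- Feature used: pyran C2 (the O1–CH carbon) is bonded to the spiro carbon, which is C6' of a menthone ring whose C1' carbonyl becomes the alkene CH of the cyclohexene. C2 is therefore the β-carbon of a β-aryloxy ketone and can open and reclose, while the quaternary C3 (methyl) and benzylic C4 (isobutyl) sit in the same pyran.
- Disconnections: C1'=C2' alkene from the ketone; cyclopentane bond C6'–CH2 by enolate spiroalkylation while C2 equilibrates; bond C2–C6' by oxocarbenium/silyl enol ether coupling; C3 by two lactone enolate alkylations; C4 by an organocatalytic Friedel–Crafts reaction.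
- Ring order: pyran (step 2), cyclohexane brought in intact as (−)-menthone (step 8), cyclopentane last (step 9), then ketone to cyclohexene, debenzylation and the two formyl groups.

Key step: step 9

Remark: chroman atoms are O1, C2, C3, C4; primed numbers (C1' carbonyl, C2' isopropyl carbon, C5' methyl carbon, C6') refer to the menthone-derived ring. The (S)-configured catalyst of step 2 is assigned to the 4R product by the usual face-shielding model of the E-iminium ion; its mirror image would be used should the sense prove opposite.

**Route**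

Step 1
Reactants: 1 isovaleraldehyde; 2 (triphenylphosphoranylidene)acetaldehyde
Product: 3 (E)-5-methylhex-2-enal
Conditions: toluene, 80 °C (1 in excess)
Reagents that add atoms: none
Why: Wittig olefination with a stabilised formyl ylide should give the E-enal, the excess of the volatile aldehyde suppressing a second homologation of the product.

Step 2
Reactants: 3 (E)-5-methylhex-2-enal; 4 3,5-bis(benzyloxy)phenol
Product: 6 (4R)-5,7-bis(benzyloxy)-4-isobutylchroman-2-ol as a mixture of C2 anomers, via open-chain hydroxyaryl aldehyde 5 (not isolated)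
Conditions: (S)-2-[diphenyl(trimethylsilyloxy)methyl]pyrrolidine (20 mol%), PhCO2H (20 mol%), toluene, 0 °C
Reagents that add atoms: none
Why: Iminium-catalysed enantioselective Friedel–Crafts alkylation followed by hemiacetalisation, in which the phenol carbon ortho to OH adds to the β-carbon of the E-iminium ion on the face away from the CPh2(OSiMe3) group, which should set C4 as R, and the phenol oxygen then closes onto the released aldehyde.

Step 3
Reactants: 6 (4R)-5,7-bis(benzyloxy)-4-isobutylchroman-2-ol
Product: 7 (4R)-5,7-bis(benzyloxy)-4-isobutylchroman-2-one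
Conditions: pyridinium chlorochromate [C5H5NH][CrO3Cl], NaOAc, CH2Cl2, 25 °C
Reagents that add atoms: none
Why: Chlorochromate oxidation of a lactol to the lactone, a standard conversion of chroman-2-ols into dihydrocoumarins that leaves the benzylic C4 centre and the benzyl ethers untouched.

Step 4
Reactants: 7 (4R)-5,7-bis(benzyloxy)-4-isobutylchroman-2-one; 8 2-chloroethyl trifluoromethanesulfonate
Product: 9 (3R,4R)-5,7-bis(benzyloxy)-3-(2-chloroethyl)-4-isobutylchroman-2-one (3,4-trans)
Conditions: LiN(SiMe3)2, THF, −78 °C; then 8, −78 °C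
Reagents that add atoms: none
Why: Lactone enolate SN2 alkylation in which the triflate end of 8 reacts far faster than the chloride end and the electrophile should enter anti to the pseudoaxial C4 isobutyl group (trans), a centre that is flattened again in step 5.

Step 5
Reactants: 9 (3R,4R)-5,7-bis(benzyloxy)-3-(2-chloroethyl)-4-isobutylchroman-2-one
Product: 10 (3S,4S)-5,7-bis(benzyloxy)-3-(2-chloroethyl)-4-isobutyl-3-methylchroman-2-one (methyl trans, chloroethyl cis to isobutyl)
Conditions: LiN(i-Pr)2, THF, −78 °C; MeI (5 equiv), −78 °C; AcOH quench at −78 °C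
Reagents that add atoms: iodomethane, CI
Why: Enolate methylation creating the quaternary C3, in which iodomethane should attack the planar enolate anti to the C4 isobutyl group (held pseudoaxial by the peri C5 benzyloxy group), while at −78 °C this intermolecular SN2 step should outrun 3-exo-tet closure of the lithium enolate onto the primary chloride.

Step 6
Reactants: 10 (3S,4S)-5,7-bis(benzyloxy)-3-(2-chloroethyl)-4-isobutyl-3-methylchroman-2-one
Product: 11 (3S,4S)-5,7-bis(benzyloxy)-3-(2-chloroethyl)-4-isobutyl-3-methylchroman-2-ol (C2 anomers)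
Conditions: i-Bu2AlH (1.1 equiv), CH2Cl2, −78 °C
Reagents that add atoms: none
Why: Partial hydride reduction of the aryl lactone stops at the lactol because the tetrahedral aluminate beside a quaternary carbon should persist at −78 °C until work-up, and the anomeric centre so formed is of no consequence.

Step 7
Reactants: 12 (−)-menthone, (2S,5R)-2-isopropyl-5-methylcyclohexanone
Product: 13 trimethyl{[(3R,6S)-6-isopropyl-3-methylcyclohex-1-en-1-yl]oxy}silane
Conditions: LiN(i-Pr)2, THF, −78 °C; Me3SiCl
Reagents that add atoms: chlorotrimethylsilane, C[Si](C)(C)Cl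
Why: Kinetic deprotonation at the less hindered C6' methylene followed by O-silylation gives the less substituted silyl enol ether and leaves C2' and C5' untouched.

Step 8
Reactants: 11 (3S,4S)-5,7-bis(benzyloxy)-3-(2-chloroethyl)-4-isobutyl-3-methylchroman-2-ol; 13 menthone trimethylsilyl enol ether (2 equiv)
Product: 14 2-[5,7-bis(benzyloxy)-3-(2-chloroethyl)-4-isobutyl-3-methylchroman-2-yl]-6-isopropyl-3-methylcyclohexan-1-one, mixture of epimers at chroman C2 and at C6'
Conditions: BF3·OEt2 (1.5 equiv), CH2Cl2, −78 → −30 °C; aq NaHCO3
Reagents that add atoms: none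
Why: Mukaiyama-type addition of a silyl enol ether to a lactol-derived oxocarbenium ion (C3 is quaternary, so the cation cannot eliminate) forms the C2–C6' bond, and the two new centres are expected as mixtures and are left so because step 9 equilibrates them.

Step 9
Reactants: 14 coupled chloroethyl ketone (epimer mixture)
Product: 17 spiro tetracyclic ketone (cyclopentane cis-fused to the pyran at C2–C3 and spiro at C6' to the 2'-isopropyl-5'-methylcyclohexan-1'-one; C2' unassigned), via primary iodide 15 (not isolated), via ring-opened phenoxide enone 16 (not isolated)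
Conditions: NaI (2 equiv), KOt-Bu (1.2 equiv), THF/t-BuOH, 0.02 M, 0 → 40 °C
Reagents that add atoms: none
Why: Proposed new method: KOt-Bu reversibly forms the C6' enolate of the β-aryloxy ketone; that enolate either expels the phenoxide (E1cB retro-oxa-Michael, giving 16, which recloses on either alkene face) or displaces the primary iodide made in the flask by Finkelstein exchange, and since only the C–C bond formation is irreversible every epimer of 14 at C2 and C6' should drain through it; the closest known reactions are the 5-exo-tet enolate spiroalkylation of 2-substituted cyclohexanones to spiro[4.5]decanones and the base epimerisation of 2-(2-oxoalkyl)chromans through ring opening and reclosure, which have not been run as one stereoconvergent operation. The cyclopentane closes 5-exo-tet with the enolate C=C exocyclic to the new ring, creating the spiro quaternary carbon, and the pyran recloses 6-exo-trig by oxa-Michael addition. Pyran C2 is fixed by the ring fusion, because a two-atom tether closes from the epimer with C6' cis to the arm by merely flattening the chroman half-chair, whereas the trans epimer would need extra pucker that the planar aryl ether segment resists. The spiro carbon is controlled by the C5' methyl group, which turns pseudoaxial to escape A(1,2) strain with the chromanyl substituent on the enolate carbon, so the arm bonds to the opposite face. The step needs C- over O-alkylation, secured because the enolate oxygen and the phenoxide oxygen could only alkylate through seven-membered rings, and it needs a single productive enolate, secured because C3 is quaternary (no enolisation or elimination on the halide side, and gem-disubstitution aids closure) and the C2' enolate can only epimerise the isopropyl carbon, which later becomes sp2.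

Step 10
Reactants: 17 spiro tetracyclic ketone
Product: 18 enol triflate (C1'(OTf)=C2'(i-Pr))
Conditions: KN(SiMe3)2, THF, −78 → 0 °C; PhNTf2, 0 → 25 °C
Reagents that add atoms: N-phenylbis(trifluoromethanesulfonimide), O=S(=O)(N(c1ccccc1)S(=O)(=O)C(F)(F)F)C(F)(F)F
Why: Enolate O-triflation in which the ketone has a single α-hydrogen (C2'–H, the spiro carbon being quaternary), so one enolate forms and is trapped, erasing the C2' stereocentre.

Step 11
Reactants: 18 enol triflate
Product: 19 spiro cyclohexene bis(benzyl ether)
Conditions: Pd(OAc)2 (10 mol%), PPh3 (20 mol%), HCO2H, n-Bu3N, DMF, 60 °C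
Reagents that add atoms: none
Why: Palladium-catalysed formate reduction of an enol triflate (oxidative addition to zerovalent palladium, formate exchange, decarboxylation, reductive elimination) replaces OTf by H with the double bond fixed at C1'=C2', and aryl benzyl ethers should survive these homogeneous conditions.

Step 12
Reactants: 19 spiro cyclohexene bis(benzyl ether)
Product: 20 5,7-dihydroxy spiro cyclohexene chroman
Conditions: BCl3, C6HMe5, CH2Cl2, −78 °C; MeOH/H2O
Reagents that add atoms: none
Why: Lewis-acid debenzylation with BCl3 and pentamethylbenzene as a non-basic benzyl cation scavenger should cleave both aryl benzyl ethers at −78 °C while sparing the trisubstituted alkene and the secondary alkyl aryl ether of the pyran.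

Step 13
Reactants: 20 5,7-dihydroxy spiro cyclohexene chroman
Product: 22 CNP0121396.1, via bis(dimethyliminium) dichloride 21 (not isolated)
Conditions: POCl3 (excess), DMF, 0 → 40 °C; then H2O, 50 °C
Reagents that add atoms: N,N-dimethylformamide, CN(C)C=O; water, O
Why: Double Vilsmeier–Haack formylation at the only free ring positions C6 and C8, each ortho/para to three oxygens, in which loss of HCl from the first iminium gives a neutral vinylogous amide still nucleophilic enough for the second attack, and hydrolysis of 21 releases both aldehydes.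

**Compound list**

1 | isovaleraldehyde (3-methylbutanal) | CC(C)CC=O | starting material
2 | (triphenylphosphoranylidene)acetaldehyde | O=CC=P(c1ccccc1)(c1ccccc1)c1ccccc1 | starting material
3 | (E)-5-methylhex-2-enal | CC(C)C/C=C/C=O | intermediate
4 | 3,5-bis(benzyloxy)phenol | Oc1cc(OCc2ccccc2)cc(OCc2ccccc2)c1 | starting material
5 | (3R)-3-[2,4-bis(benzyloxy)-6-hydroxyphenyl]-5-methylhexanal (open-chain adduct) | CC(C)C[C@H](CC=O)c1c(O)cc(OCc2ccccc2)cc1OCc1ccccc1 | intermediate
6 | (4R)-5,7-bis(benzyloxy)-4-isobutylchroman-2-ol, C2 anomers | CC(C)C[C@H]1c2c(OCc3ccccc3)cc(OCc3ccccc3)cc2OC(O)C1 | intermediate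
7 | (4R)-5,7-bis(benzyloxy)-4-isobutylchroman-2-one | CC(C)C[C@H]1c2c(OCc3ccccc3)cc(OCc3ccccc3)cc2OC(=O)C1 | intermediate
8 | 2-chloroethyl trifluoromethanesulfonate | ClCCOS(=O)(=O)C(F)(F)F | starting material
9 | (3R,4R)-5,7-bis(benzyloxy)-3-(2-chloroethyl)-4-isobutylchroman-2-one (3,4-trans) | CC(C)C[C@H]1c2c(OCc3ccccc3)cc(OCc3ccccc3)cc2OC(=O)[C@@H]1CCCl | intermediate
10 | (3S,4S)-5,7-bis(benzyloxy)-3-(2-chloroethyl)-4-isobutyl-3-methylchroman-2-one (methyl trans, chloroethyl cis to isobutyl) | CC(C)C[C@H]1c2c(OCc3ccccc3)cc(OCc3ccccc3)cc2OC(=O)[C@@]1(C)CCCl | intermediate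
11 | (3S,4S)-5,7-bis(benzyloxy)-3-(2-chloroethyl)-4-isobutyl-3-methylchroman-2-ol, C2 anomers | CC(C)C[C@H]1c2c(OCc3ccccc3)cc(OCc3ccccc3)cc2OC(O)[C@@]1(C)CCCl | intermediate
12 | (−)-menthone, (2S,5R)-2-isopropyl-5-methylcyclohexanone | CC(C)[C@@H]1CC[C@@H](C)CC1=O | starting material
13 | trimethyl{[(3R,6S)-6-isopropyl-3-methylcyclohex-1-en-1-yl]oxy}silane | C[C@@H]1CC[C@@H](C(C)C)C(O[Si](C)(C)C)=C1 | intermediate
14 | 2-[5,7-bis(benzyloxy)-3-(2-chloroethyl)-4-isobutyl-3-methylchroman-2-yl]-6-isopropyl-3-methylcyclohexan-1-one; chroman C3, C4 as in 11, C2' and C5' as in 12; epimers at chroman C2 and C6' | CC(C)C[C@H]1c2c(OCc3ccccc3)cc(OCc3ccccc3)cc2OC(C2C(=O)[C@H](C(C)C)CC[C@H]2C)[C@@]1(C)CCCl | intermediate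
15 | iodoethyl analogue of 14 (same epimer mixture) | CC(C)C[C@H]1c2c(OCc3ccccc3)cc(OCc3ccccc3)cc2OC(C2C(=O)[C@H](C(C)C)CC[C@H]2C)[C@@]1(C)CCI | intermediate
16 | ring-opened 2-alkylidene ketone with free phenol (present as its potassium phenoxide; alkene geometry and C2' unassigned) | CC(C)C[C@H]([C@](C)(CCI)C=C1C(=O)C(C(C)C)CC[C@H]1C)c1c(O)cc(OCc2ccccc2)cc1OCc1ccccc1 | intermediate
17 | spiro tetracyclic ketone: 5,7-bis(benzyloxy)-4-isobutyl-3-methylchroman with C2 and C3 cis-bridged by CH2CH2–C6', C6' being the spiro carbon of a 2'-isopropyl-5'-methylcyclohexan-1'-one; bridge cis to isobutyl, C3 methyl and C2–H on the other face, bridge CH2 trans to the C5' methyl; C2' unassigned | CC(C)C[C@H]1c2c(OCc3ccccc3)cc(OCc3ccccc3)cc2O[C@@H]2[C@@]1(C)CC[C@@]21C(=O)C(C(C)C)CC[C@H]1C | intermediate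
18 | enol triflate of 17 (C1'(OTf)=C2') | CC(C)C[C@H]1c2c(OCc3ccccc3)cc(OCc3ccccc3)cc2O[C@@H]2[C@@]1(C)CC[C@@]21C(OS(=O)(=O)C(F)(F)F)=C(C(C)C)CC[C@H]1C | intermediate
19 | spiro cyclohexene bis(benzyl ether) (C1'H=C2'(i-Pr)) | CC(C)C[C@H]1c2c(OCc3ccccc3)cc(OCc3ccccc3)cc2O[C@@H]2[C@@]1(C)CC[C@@]21C=C(C(C)C)CC[C@H]1C | intermediate
20 | 5,7-dihydroxy spiro cyclohexene chroman | CC(C)C[C@H]1c2c(O)cc(O)cc2O[C@@H]2[C@@]1(C)CC[C@@]21C=C(C(C)C)CC[C@H]1C | intermediate
21 | 6,8-bis(dimethyliminiomethyl) derivative of 20, dichloride | CC(C)C[C@H]1c2c(O)c(C=[N+](C)C)c(O)c(C=[N+](C)C)c2O[C@@H]2[C@@]1(C)CC[C@@]21C=C(C(C)C)CC[C@H]1C.[Cl-].[Cl-] | intermediate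
22 | CNP0121396.1, the 5,7-dihydroxy-6,8-dicarbaldehyde (stereochemistry as in 19) | CC(C)C[C@H]1c2c(O)c(C=O)c(O)c(C=O)c2O[C@@H]2[C@@]1(C)CC[C@@]21C=C(C(C)C)CC[C@H]1C | target

**Step count and risks**

Total step count: 13. Longest linear sequence: 12 steps (steps 1–6 and 8–13, from isovaleraldehyde 1); step 7 is the one-step branch from (−)-menthone.

Steps most likely to fail:

1. Step 9 (the new method). The ring-opened phenoxide may become the resting state, so that the scarce closed enolate cyclises too slowly and material drains away by seven-membered O-alkylation or intermolecular alkylation. Closure through the trans-fused or methyl-syn transition state would also erode the stereochemical funnel. The fallback uses known chemistry and has no alkylating carbon in the ring closure. Setting out from 14, the chloride is exchanged (NaI, acetone, reflux) and iodide 15 is isolated. Me3NO in DMSO at 25 °C oxidises the primary iodide (Kornblum-type N-oxide oxidation) to the keto aldehyde F1. Catalytic KOt-Bu in t-BuOH/THF at 0 °C should then close the cyclopentane by intramolecular aldol addition of the C6' enolate to the aldehyde (5-exo-trig) to give the spiro β-hydroxy ketone F2; every competing step, retro-oxa-Michael opening included, is reversible here. PhOC(S)Cl, pyridine and DMAP give the phenyl thionocarbonate F3. Barton–McCombie deoxygenation (Bu3SnH, AIBN, toluene, 90 °C, high stannane concentration to outrun 1,2-acyl shift of the β-keto radical) returns to the route at 17.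

2. Step 8. Capture of the neopentyl-type oxocarbenium ion by the hindered trisubstituted enol ether may be slow, so that protodesilylation of 13 and Friedel–Crafts attack of the electron-rich arene of a second molecule on the cation take over. The fallback sets out from 11. Addition of the kinetic lithium enolate of 12 (LiN(i-Pr)2, THF, −78 °C, 2.2 equiv; the first equivalent opens the lactol to the phenoxide aldehyde) should give the β-hydroxy ketone F4 by directed aldol addition. TsOH (cat.) in toluene at 60 °C dehydrates it to the enone, onto which the phenol closes by oxa-Michael addition, returning to the route at 14.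

3. Step 5. Methylation of the hindered lithium enolate may be slow enough that 3-exo-tet closure onto the chloride (spirocyclopropane formation) or ketene-forming ring opening intervenes on warming. The fallback carries the arm as a silyl ether that cannot leave. From 7, LiN(SiMe3)2 and (2-iodoethoxy)(tert-butyl)dimethylsilane (THF/DMPU, −78 → −30 °C) give the silyloxyethyl lactone F5. LiN(i-Pr)2 and MeI give the quaternary lactone F6 under the same facial control. i-Bu2AlH gives the lactol F7, and BF3·OEt2 with 13 gives the coupled ketone F8. HF·pyridine (THF, 0 °C) frees the alcohol F9 without basic ring opening. I2, PPh3 and imidazole (CH2Cl2, 0 °C) convert it into iodide 15, where the route is rejoined and step 9 is run with KOt-Bu alone.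

**Further compounds**

F1 | step 9 | keto aldehyde, the 3-(2-oxoethyl) analogue of 14 | CC(C)C[C@H]1c2c(OCc3ccccc3)cc(OCc3ccccc3)cc2OC(C2C(=O)[C@H](C(C)C)CC[C@H]2C)[C@@]1(C)CC=O
F2 | step 9 | spiro β-hydroxy ketone, 17 bearing OH on the cyclopentane CH next to the spiro carbon (carbinol epimers) | CC(C)C[C@H]1c2c(OCc3ccccc3)cc(OCc3ccccc3)cc2O[C@@H]2[C@@]1(C)CC(O)[C@@]21C(=O)C(C(C)C)CC[C@H]1C
F3 | step 9 | O-phenyl thionocarbonate of F2 | CC(C)C[C@H]1c2c(OCc3ccccc3)cc(OCc3ccccc3)cc2O[C@@H]2[C@@]1(C)CC(OC(=S)Oc3ccccc3)[C@@]21C(=O)C(C(C)C)CC[C@H]1C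
F4 | step 8 | open-chain aldol adduct (β-hydroxy ketone with free phenol; carbinol and C6' epimers) | CC(C)C[C@H]([C@](C)(CCCl)C(O)C1C(=O)[C@H](C(C)C)CC[C@H]1C)c1c(O)cc(OCc2ccccc2)cc1OCc1ccccc1
F5 | step 5 | 3-[2-(tert-butyldimethylsilyloxy)ethyl] lactone, 3,4-trans | CC(C)C[C@H]1c2c(OCc3ccccc3)cc(OCc3ccccc3)cc2OC(=O)[C@@H]1CCO[Si](C)(C)C(C)(C)C
F6 | step 5 | 3-methyl-3-[2-(tert-butyldimethylsilyloxy)ethyl] lactone, methyl trans to isobutyl | CC(C)C[C@H]1c2c(OCc3ccccc3)cc(OCc3ccccc3)cc2OC(=O)[C@@]1(C)CCO[Si](C)(C)C(C)(C)C
F7 | step 5 | corresponding chroman-2-ol (C2 anomers) | CC(C)C[C@H]1c2c(OCc3ccccc3)cc(OCc3ccccc3)cc2OC(O)[C@@]1(C)CCO[Si](C)(C)C(C)(C)C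
F8 | step 5 | silyloxyethyl analogue of 14 (epimers at chroman C2 and C6') | CC(C)C[C@H]1c2c(OCc3ccccc3)cc(OCc3ccccc3)cc2OC(C2C(=O)[C@H](C(C)C)CC[C@H]2C)[C@@]1(C)CCO[Si](C)(C)C(C)(C)C
F9 | step 5 | hydroxyethyl analogue of 14 (epimers at chroman C2 and C6') | CC(C)C[C@H]1c2c(OCc3ccccc3)cc(OCc3ccccc3)cc2OC(C2C(=O)[C@H](C(C)C)CC[C@H]2C)[C@@]1(C)CCO
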